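**Plan**
- Feature used: ring A of the decalin (C1–C5 and C10, with the 2α-oxygen, the two methyls on C4 and the methyl on C10) can be bought as a hydroxylated trimethylcyclohexanone, so an acid-triggered closure only has to make C9–C10 and C8–O, that is ring B and the γ-lactone.
- Cuts, from the target backwards: C1′–C8a′ and C4′–C4a′ (methoxy-enedione ring); the chromone pyranone ring; C12–C4a′ and C15–C8a′ (cyclohexadiene); C12=C13 and C14=C15 (back to the lactone carbonyl C12); C9–C10 and C8–O (key step); C7–C8 and C5–C6 (side chain).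
- Forward: ring A is bought; the side chain is attached by Stille and B-alkyl Suzuki couplings; ring B and the lactone close together; the lactone is opened to the 12,14-diene; the cyclohexadiene, the chromone and last the enedione ring are added; desilylation ends the route.
- Stereochemistry: C2 comes from (4R,6R)-actinol and relays C5, C10, C9 and C8 in the cyclization (the E-olefin comes from a syn-hydrozirconation); C5′ is set by a chiral copper catalyst; C4a′ and C8a′ follow from annulation anti to the C5′ substituent.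

Key step: step 8

Numbering: terpenoid carbons carry labdane numbers (side chain C11, C12; diene C12=C13(C16)–C14=C15); the new carbocycle carries primed naphthalene numbers (C5′ = C12, C6′ = C13, C7′ = C14, C8′ = C15); all decalin compounds have the absolute configuration of (+)-sclareolide.
Assumption: which antipode of the amino amide ligand in step 18 gives the (6R) centre is taken to be settled by a test run with both, because the decalin centres are too remote to override the catalyst; sulfone 26 is used racemic because its stereocentre becomes the C1′ carbonyl.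

**Step 1**
Reactants: 1 pent-3-yn-1-ol
Product: 2 tert-butyldimethyl(pent-3-yn-1-yloxy)silane
Conditions: TBSCl, imidazole, DMF, 0 °C to rt
Reagents that add atoms: tert-butyldimethylsilyl chloride, CC(C)(C)[Si](C)(C)Cl
Why: Imidazole-promoted silylation of the primary alcohol is a routine protection that keeps the hydroxyl from consuming the zirconium hydride in the next step.

**Step 2**
Reactants: 2 tert-butyldimethyl(pent-3-yn-1-yloxy)silane
Product: 4 (E)-tert-butyl[(4-iodopent-3-en-1-yl)oxy]dimethylsilane, via alkenylzirconocene chloride 3 (not isolated)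
Conditions: Cp2Zr(H)Cl (excess), THF, rt to 45 °C; then I2, 0 °C
Reagents that add atoms: iodine, [I][I]
Why: syn-Hydrozirconation of the internal alkyne, equilibrated with excess hydride to the alkenylzirconium that carries the metal on the less hindered, methyl-bearing carbon, followed by iododezirconation with retention, should give the (E)-iodide in which iodine and the olefinic hydrogen are cis (hydrozirconation–iodination).

**Step 3**
Reactants: 5 (4R,6R)-actinol
Product: 6 (1R,3R)-3,5,5-trimethyl-4-oxocyclohexyl benzoate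
Conditions: BzCl, pyridine, DMAP (cat.), CH2Cl2, 0 °C to rt
Reagents that add atoms: benzoyl chloride, O=C(Cl)c1ccccc1
Why: Nucleophile-catalysed esterification of the secondary alcohol installs, before any cation chemistry, the electron-poor ester that the later C2 needs, and leaves the carbinol centre untouched.

**Step 4**
Reactants: 6 (1R,3R)-3,5,5-trimethyl-4-oxocyclohexyl benzoate
Product: 7 (4R)-4-benzoyloxy-2,6,6-trimethylcyclohex-1-en-1-yl trifluoromethanesulfonate
Conditions: Tf2O, 2,6-di-tert-butyl-4-methylpyridine, CH2Cl2, 0 °C to rt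
Reagents that add atoms: trifluoromethanesulfonic anhydride, O=S(=O)(OS(=O)(=O)C(F)(F)F)C(F)(F)F
Why: O-Triflation of the ketone under non-enolate conditions and loss of the only α-proton gives the tetrasubstituted enol triflate (vinyl triflate formation with Tf2O and a hindered pyridine), which avoids an enolate that could attack the benzoate; the methyl-bearing centre of actinol is erased on purpose and the carbinol centre is unaffected.

**Step 5**
Reactants: 7 (4R)-4-benzoyloxy-2,6,6-trimethylcyclohex-1-en-1-yl trifluoromethanesulfonate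
Product: 8 (1R)-3,5,5-trimethyl-4-vinylcyclohex-3-en-1-yl benzoate
Conditions: tributyl(vinyl)stannane, Pd(PPh3)4 (cat.), LiCl, THF, 65 °C
Reagents that add atoms: tributyl(vinyl)stannane, C=C[Sn](CCCC)(CCCC)CCCC
Why: Stille coupling of a hindered cyclohexenyl triflate with a vinylstannane in the presence of LiCl is well established and is neutral enough for the benzoate; it forms C5–C6.

**Step 6**
Reactants: 8 (1R)-3,5,5-trimethyl-4-vinylcyclohex-3-en-1-yl benzoate; 4 (E)-tert-butyl[(4-iodopent-3-en-1-yl)oxy]dimethylsilane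
Product: 10 (1R)-4-[(3E)-6-(tert-butyldimethylsilyloxy)-3-methylhex-3-en-1-yl]-3,5,5-trimethylcyclohex-3-en-1-yl benzoate, via B-alkyl-9-BBN adduct 9 (not isolated)
Conditions: 9-BBN, THF, 0 °C to rt; then 4, PdCl2(dppf) (cat.; dppf = 1,1'-bis(diphenylphosphino)ferrocene), AsPh3, Cs2CO3, DMF/H2O, rt
Reagents that add atoms: none
Why: 9-BBN adds only to the terminal vinyl carbon of the twisted diene, and the primary alkylborane undergoes B-alkyl Suzuki–Miyaura coupling with the vinyl iodide with retention of geometry, which forms C7–C8 and fixes the (E)-trisubstituted C8=C9 olefin.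

**Step 7**
Reactants: 10 (1R)-4-[(3E)-6-(tert-butyldimethylsilyloxy)-3-methylhex-3-en-1-yl]-3,5,5-trimethylcyclohex-3-en-1-yl benzoate
Product: 12 (3E)-6-[(4R)-4-benzoyloxy-2,6,6-trimethylcyclohex-1-en-1-yl]-4-methylhex-3-enoic acid, via primary alcohol 11 (not isolated)
Conditions: CrO3, H2SO4, H2O, acetone, 0 °C
Reagents that add atoms: water, O
Why: Aqueous chromic acid cleaves the primary silyl ether and oxidises the homoallylic alcohol through the aldehyde hydrate to the β,γ-unsaturated acid without moving the double bond (Jones oxidation).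

**Step 8**
Reactants: 12 (3E)-6-[(4R)-4-benzoyloxy-2,6,6-trimethylcyclohex-1-en-1-yl]-4-methylhex-3-enoic acid
Product: 13 2α-benzoyloxysclareolide (2α-benzoyloxy-13,14,15,16-tetranorlabdan-12,8α-olide)
Conditions: ClSO3H (excess), 2-nitropropane, −78 °C; then Et3N, aq NaHCO3
Reagents that add atoms: none
Why: Chlorosulfonic acid protonates the tetrasubstituted C5=C10 olefin at C5, the tertiary C10 cation is attacked by C9 of the (E)-C8=C9 olefin, and the carboxyl oxygen then captures the C8 cation and loses its proton (stepwise cationic bicyclization with lactone termination). The closest known reaction is the superacid cyclization of (E)-monocyclohomofarnesic acid to sclareolide, of which this is the 2-acyloxy analogue. Ring B closes 6-endo-trig through a chair in which the C5 side chain is equatorial, and the lactone closes 5-exo-trig on the C8 cation. C5 and C10 arise trans because C9 bonds to C10 on the face that leaves the C10 methyl axial and anti to H5, while H9 and the 8α-oxygen follow from anti addition of C10 and oxygen across the (E)-olefin. The step needs selection between the two faces of ring A, and this is secured by the C2 benzoate, which stays equatorial in the chair–chair transition state because the other face would set it 1,3-diaxial to the C10 methyl and the axial C4 methyl. A benzoate is used because an electron-poor ester at C2 should neither ionize nor bridge to the C10 cation under the acid.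

**Step 9**
Reactants: 13 2α-benzoyloxysclareolide
Product: 14 2α,8α-dihydroxy-13,14,15,16-tetranorlabdan-12-oic acid N-methoxy-N-methylamide
Conditions: MeNH(OMe)·HCl, AlMe3 (excess), CH2Cl2, 0 to 40 °C; aq KNaC4H4O6 work-up
Reagents that add atoms: N,O-dimethylhydroxylamine hydrochloride, CNOC.Cl
Why: The chloro(methyl)aluminium amide formed from AlMe3 and the amine hydrochloride aminolyses both acyl–oxygen bonds, opening the γ-lactone to the hydroxy amide and releasing the C2 alcohol from the benzoate (aluminium-amide aminolysis of esters); no stereocentre is involved.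

**Step 10**
Reactants: 14 2α,8α-dihydroxy-13,14,15,16-tetranorlabdan-12-oic acid N-methoxy-N-methylamide
Product: 15 2α,8α-bis(triethylsilyloxy)-13,14,15,16-tetranorlabdan-12-oic acid N-methoxy-N-methylamide
Conditions: TESOTf, 2,6-lutidine, CH2Cl2, −78 to 0 °C
Reagents that add atoms: triethylsilyl trifluoromethanesulfonate, CC[Si](CC)(CC)OS(=O)(=O)C(F)(F)F
Why: The silyl triflate with 2,6-lutidine silylates the secondary and the hindered tertiary alcohol alike, which blocks relactonisation and later oxa-Michael addition of the C8 hydroxyl.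

**Step 11**
Reactants: 15 2α,8α-bis(triethylsilyloxy)-13,14,15,16-tetranorlabdan-12-oic acid N-methoxy-N-methylamide
Product: 16 2α,8α-bis(triethylsilyloxy)-13,14,15,16-tetranorlabdan-12-al
Conditions: i-Bu2AlH, THF, −78 °C; aq KNaC4H4O6
Reagents that add atoms: none
Why: Hydride addition to the N-methoxy-N-methylamide stops at the chelated tetrahedral aluminium intermediate, which gives the aldehyde on work-up (amide-to-aldehyde reduction).

**Step 12**
Reactants: 16 2α,8α-bis(triethylsilyloxy)-13,14,15,16-tetranorlabdan-12-al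
Product: 17 (12E)-2α,8α-bis(triethylsilyloxy)-15-norlabd-12-en-14-al
Conditions: Ph3P=C(CH3)CHO, toluene, 90 °C
Reagents that add atoms: 2-(triphenylphosphoranylidene)propanal, CC(C=O)=P(c1ccccc1)(c1ccccc1)c1ccccc1
Why: The stabilised formyl ylide reacts under thermodynamic control and gives the (E)-2-methylenal, with C11 trans to the formyl group (Wittig reaction).

**Step 13**
Reactants: 17 (12E)-2α,8α-bis(triethylsilyloxy)-15-norlabd-12-en-14-al
Product: 18 (12E)-2α,8α-bis(triethylsilyloxy)labda-12,14-diene
Conditions: Ph3PCH3Br, KN(SiMe3)2, THF, −78 to 0 °C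
Reagents that add atoms: methyltriphenylphosphonium bromide, C[P+](c1ccccc1)(c1ccccc1)c1ccccc1.[Br-]
Why: Wittig methylenation of the enal gives the terminal diene without touching the (12E)-olefin, the silyl ethers or any stereocentre.

**Step 14**
Reactants: 19 propiolic acid; 20 3,5-dimethyl-1H-pyrazole
Product: 21 1-(3,5-dimethyl-1H-pyrazol-1-yl)prop-2-yn-1-one
Conditions: N,N'-dicyclohexylcarbodiimide, CH2Cl2, −10 °C to rt
Reagents that add atoms: none
Why: Carbodiimide coupling of the acid with the pyrazole N–H gives the N-acylpyrazole, an activated amide that can bind a metal through oxygen and N2 (carbodiimide-mediated acylation).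

**Step 15**
Reactants: 22 2',4',6'-trihydroxyacetophenone
Product: 23 2'-hydroxy-4',6'-bis(tert-butyldimethylsilyloxy)acetophenone
Conditions: TBSCl (2 equiv), imidazole, DMF, 0 °C
Reagents that add atoms: tert-butyldimethylsilyl chloride, CC(C)(C)[Si](C)(C)Cl
Why: The para hydroxyl and one of the two equivalent ortho hydroxyls are silylated, while the remaining ortho hydroxyl is held back by its hydrogen bond to the ketone (selective silylation of a chelated polyphenol).

**Step 16**
Reactants: 24 4-methoxyfuran-2(5H)-one (methyl tetronate)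
Product: 25 5-bromo-4-methoxyfuran-2(5H)-one (racemic)
Conditions: NBS, AIBN (cat.), PhCF3, 80 °C
Reagents that add atoms: N-bromosuccinimide, O=C1CCC(=O)N1Br
Why: Radical bromination at C5, which is both allylic and α to the ring oxygen, is the usual entry to 5-substituted tetronates (Wohl–Ziegler bromination).

**Step 17**
Reactants: 25 5-bromo-4-methoxyfuran-2(5H)-one
Product: 26 4-methoxy-5-(phenylsulfonyl)furan-2(5H)-one (racemic)
Conditions: PhSO2Na, DMF, rt
Reagents that add atoms: sodium benzenesulfinate, [Na+].[O-]S(=O)c1ccccc1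
Why: S-Alkylation of the sulfinate by the reactive α-alkoxy allylic bromide gives the sulfone, in the same way as sulfonylphthalides are made from bromophthalides (nucleophilic substitution).

**Step 18**
Reactants: 18 (12E)-2α,8α-bis(triethylsilyloxy)labda-12,14-diene; 21 1-(3,5-dimethyl-1H-pyrazol-1-yl)prop-2-yn-1-one
Product: 27 [(6R)-6-(2α,8α-bis(triethylsilyloxy)driman-11-yl)-5-methylcyclohexa-1,4-dien-1-yl](3,5-dimethylpyrazol-1-yl)methanone
Conditions: Cu(NTf2)2 (10 mol %), chiral 3-(2-naphthyl)alanine amide ligand (11 mol %), 4 Å MS, CH2Cl2, −40 to 0 °C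
Reagents that add atoms: none
Why: Two-point binding of the N-acylpyrazole to divalent copper activates the alkyne for a Diels–Alder reaction in which the acyl-bearing carbon bonds to the substituted diene terminus C12 and the free alkyne carbon to C15 (ortho rule for a 1-alkyl diene), and the aryl group of the ligand shields one face of the bound dienophile, so that the chosen antipode sets the (6R) centre at former C12 by reagent control (chiral Lewis acid-catalysed Diels–Alder reaction of an alkynoyl pyrazole).

**Step 19**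
Reactants: 27 the acylpyrazole of step 18; 23 2'-hydroxy-4',6'-bis(tert-butyldimethylsilyloxy)acetophenone
Product: 29 2-[(6R)-6-(2α,8α-bis(triethylsilyloxy)driman-11-yl)-5-methylcyclohexa-1,4-dien-1-yl]-5,7-bis(tert-butyldimethylsilyloxy)-4H-chromen-4-one, via o-hydroxyaryl 1,3-diketone 28 (not isolated)
Conditions: 23, LiN(SiMe3)2 (2 equiv), THF, −78 °C; add 27, −78 to −30 °C; AcOH; then camphorsulfonic acid (cat.), 4 Å MS, CH2Cl2, rt
Reagents that add atoms: none
Why: C-Acylation of the lithium enolate of 23 by the N-acylpyrazole (Claisen condensation with an activated amide, the expelled pyrazolide being the only other base present, so that the doubly allylic C6–H is left alone) gives the o-hydroxyaryl 1,3-diketone, which cyclodehydrates under mild acid to the chromone (Baker–Venkataraman-type chromone synthesis); the C6 centre is not touched and the ortho silyloxy group ends as the 5-silyloxy group.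

**Step 20**
Reactants: 29 the chromone of step 19; 26 4-methoxy-5-(phenylsulfonyl)furan-2(5H)-one
Product: 30 (4aS,5R,8aR)-4a-[5,7-bis(tert-butyldimethylsilyloxy)-4-oxo-4H-chromen-2-yl]-5-[2α,8α-bis(triethylsilyloxy)driman-11-yl]-2-methoxy-6-methyl-4a,5,8,8a-tetrahydronaphthalene-1,4-dione
Conditions: 26 (1.3 equiv), LiN(SiMe3)2 (1.25 equiv), THF, −78 °C; add 29, −78 to −10 °C; then AcOH
Reagents that add atoms: none
Why: Proposed new method: the lithium anion of 26, a furanolate stabilised by the sulfonyl group, should add through C5 of the furanone to the alkene terminus C8a′ of 29 (1,6-addition to the chromone vinylogue), the chromone-stabilised carbanion at C4a′ should then acylate itself on the lactone carbonyl (Dieckmann closure), and collapse of the bridged alkoxide with loss of benzenesulfinate should give the 2-methoxy-ene-1,4-dione with the methoxy group next to C1′; both new bonds form on one face (a stepwise anionic [4+2]) and anti to the pseudoaxial C5′ substituent, which sets C4a′ (S) and C8a′ (R) cis-fused with the chromone and H8a′ syn to the drimanylmethyl group; the closest known reaction type is the Hauser–Kraus annulation of 3-sulfonylphthalides with Michael acceptors, here transferred to a non-benzo tetronate donor and a vinylogous acceptor.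

**Step 21**
Reactants: 30 the tetrasilyl ether of step 20
Product: 31 (4aS,5R,8aR)-4a-(5,7-dihydroxy-4-oxo-4H-chromen-2-yl)-5-(2α,8α-dihydroxydriman-11-yl)-2-methoxy-6-methyl-4a,5,8,8a-tetrahydronaphthalene-1,4-dione (CNP0267683.1)
Conditions: HF·pyridine, pyridine, THF, 0 °C to rt
Reagents that add atoms: none
Why: Buffered fluoride cleaves the two aryl and the two alkyl silyl ethers under non-basic conditions (global desilylation), so the cis ring fusion at C8a′, the methoxy enedione and the tertiary alcohol should survive.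

**Compound list**
1 | pent-3-yn-1-ol | CC#CCCO | starting material
2 | tert-butyldimethyl(pent-3-yn-1-yloxy)silane | CC#CCCO[Si](C)(C)C(C)(C)C | intermediate
3 | (E)-alkenylzirconocene chloride, Cp2Zr(Cl)[C(CH3)=CHCH2CH2OTBS] (Cp drawn σ-bonded) | C/C(=C\CCO[Si](C)(C)C(C)(C)C)[Zr](Cl)(C1C=CC=C1)C1C=CC=C1 | intermediate (not isolated)
4 | (E)-tert-butyl[(4-iodopent-3-en-1-yl)oxy]dimethylsilane | C/C([I])=C\CCO[Si](C)(C)C(C)(C)C | intermediate
5 | (4R,6R)-actinol, (4R,6R)-4-hydroxy-2,2,6-trimethylcyclohexanone | O=C1[C@H](C)C[C@@H](O)CC1(C)C | starting material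
6 | (1R,3R)-3,5,5-trimethyl-4-oxocyclohexyl benzoate | O=C1[C@H](C)C[C@@H](OC(=O)c2ccccc2)CC1(C)C | intermediate
7 | (4R)-4-benzoyloxy-2,6,6-trimethylcyclohex-1-en-1-yl trifluoromethanesulfonate | O=S(=O)(OC1=C(C)C[C@@H](OC(=O)c2ccccc2)CC1(C)C)C(F)(F)F | intermediate
8 | (1R)-3,5,5-trimethyl-4-vinylcyclohex-3-en-1-yl benzoate | C=CC1=C(C)C[C@@H](OC(=O)c2ccccc2)CC1(C)C | intermediate
9 | (1R)-4-[2-(9-borabicyclo[3.3.1]nonan-9-yl)ethyl]-3,5,5-trimethylcyclohex-3-en-1-yl benzoate | C(CB1C2CCCC1CCC2)C1=C(C)C[C@@H](OC(=O)c2ccccc2)CC1(C)C | intermediate (not isolated)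
10 | (1R)-4-[(3E)-6-(tert-butyldimethylsilyloxy)-3-methylhex-3-en-1-yl]-3,5,5-trimethylcyclohex-3-en-1-yl benzoate | CC(C)(C)[Si](C)(C)OCC/C=C(\C)CCC1=C(C)C[C@@H](OC(=O)c2ccccc2)CC1(C)C | intermediate
11 | (1R)-4-[(3E)-6-hydroxy-3-methylhex-3-en-1-yl]-3,5,5-trimethylcyclohex-3-en-1-yl benzoate | OCC/C=C(\C)CCC1=C(C)C[C@@H](OC(=O)c2ccccc2)CC1(C)C | intermediate (not isolated)
12 | (3E)-6-[(4R)-4-benzoyloxy-2,6,6-trimethylcyclohex-1-en-1-yl]-4-methylhex-3-enoic acid | OC(=O)C/C=C(\C)CCC1=C(C)C[C@@H](OC(=O)c2ccccc2)CC1(C)C | intermediate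
13 | 2α-benzoyloxysclareolide | O=C1C[C@@H]2[C@@]3(C)C[C@@H](OC(=O)c4ccccc4)CC(C)(C)[C@@H]3CC[C@@]2(C)O1 | intermediate
14 | 2α,8α-dihydroxy-13,14,15,16-tetranorlabdan-12-oic acid N-methoxy-N-methylamide | CON(C)C(=O)C[C@@H]1[C@@]2(C)C[C@@H](O)CC(C)(C)[C@@H]2CC[C@@]1(C)O | intermediate
15 | 2α,8α-bis(triethylsilyloxy)-13,14,15,16-tetranorlabdan-12-oic acid N-methoxy-N-methylamide | CON(C)C(=O)C[C@@H]1[C@@]2(C)C[C@@H](O[Si](CC)(CC)CC)CC(C)(C)[C@@H]2CC[C@@]1(C)O[Si](CC)(CC)CC | intermediate
16 | 2α,8α-bis(triethylsilyloxy)-13,14,15,16-tetranorlabdan-12-al | O=CC[C@@H]1[C@@]2(C)C[C@@H](O[Si](CC)(CC)CC)CC(C)(C)[C@@H]2CC[C@@]1(C)O[Si](CC)(CC)CC | intermediate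
17 | (12E)-2α,8α-bis(triethylsilyloxy)-15-norlabd-12-en-14-al | O=C/C(C)=C/C[C@@H]1[C@@]2(C)C[C@@H](O[Si](CC)(CC)CC)CC(C)(C)[C@@H]2CC[C@@]1(C)O[Si](CC)(CC)CC | intermediate
18 | (12E)-2α,8α-bis(triethylsilyloxy)labda-12,14-diene | C=C/C(C)=C/C[C@@H]1[C@@]2(C)C[C@@H](O[Si](CC)(CC)CC)CC(C)(C)[C@@H]2CC[C@@]1(C)O[Si](CC)(CC)CC | intermediate
19 | propiolic acid | C#CC(=O)O | starting material
20 | 3,5-dimethyl-1H-pyrazole | Cc1cc(C)[nH]n1 | starting material
21 | 1-(3,5-dimethyl-1H-pyrazol-1-yl)prop-2-yn-1-one | C#CC(=O)n1nc(C)cc1C | intermediate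
22 | 2',4',6'-trihydroxyacetophenone | CC(=O)c1c(O)cc(O)cc1O | starting material
23 | 2'-hydroxy-4',6'-bis(tert-butyldimethylsilyloxy)acetophenone | CC(=O)c1c(O)cc(O[Si](C)(C)C(C)(C)C)cc1O[Si](C)(C)C(C)(C)C | intermediate
24 | 4-methoxyfuran-2(5H)-one (methyl tetronate) | COC1=CC(=O)OC1 | starting material
25 | 5-bromo-4-methoxyfuran-2(5H)-one (racemic) | COC1=CC(=O)OC1Br | intermediate
26 | 4-methoxy-5-(phenylsulfonyl)furan-2(5H)-one (racemic) | COC1=CC(=O)OC1S(=O)(=O)c1ccccc1 | intermediate
27 | [(6R)-6-(2α,8α-bis(triethylsilyloxy)driman-11-yl)-5-methylcyclohexa-1,4-dien-1-yl](3,5-dimethylpyrazol-1-yl)methanone | Cc1cc(C)n(n1)C(=O)C1=CCC=C(C)[C@H]1C[C@@H]1[C@@]2(C)C[C@@H](O[Si](CC)(CC)CC)CC(C)(C)[C@@H]2CC[C@@]1(C)O[Si](CC)(CC)CC | intermediate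
28 | 1-[2-hydroxy-4,6-bis(tert-butyldimethylsilyloxy)phenyl]-3-[(6R)-6-(2α,8α-bis(triethylsilyloxy)driman-11-yl)-5-methylcyclohexa-1,4-dien-1-yl]propane-1,3-dione | O=C(CC(=O)c1c(O)cc(O[Si](C)(C)C(C)(C)C)cc1O[Si](C)(C)C(C)(C)C)C1=CCC=C(C)[C@H]1C[C@@H]1[C@@]2(C)C[C@@H](O[Si](CC)(CC)CC)CC(C)(C)[C@@H]2CC[C@@]1(C)O[Si](CC)(CC)CC | intermediate (not isolated)
29 | 2-[(6R)-6-(2α,8α-bis(triethylsilyloxy)driman-11-yl)-5-methylcyclohexa-1,4-dien-1-yl]-5,7-bis(tert-butyldimethylsilyloxy)-4H-chromen-4-one | O=c1cc(C2=CCC=C(C)[C@H]2C[C@@H]2[C@@]3(C)C[C@@H](O[Si](CC)(CC)CC)CC(C)(C)[C@@H]3CC[C@@]2(C)O[Si](CC)(CC)CC)oc2cc(O[Si](C)(C)C(C)(C)C)cc(O[Si](C)(C)C(C)(C)C)c12 | intermediate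
30 | (4aS,5R,8aR)-4a-[5,7-bis(tert-butyldimethylsilyloxy)-4-oxo-4H-chromen-2-yl]-5-[2α,8α-bis(triethylsilyloxy)driman-11-yl]-2-methoxy-6-methyl-4a,5,8,8a-tetrahydronaphthalene-1,4-dione | COC1=CC(=O)[C@@]2(c3cc(=O)c4c(O[Si](C)(C)C(C)(C)C)cc(O[Si](C)(C)C(C)(C)C)cc4o3)[C@H](C[C@@H]3[C@@]4(C)C[C@@H](O[Si](CC)(CC)CC)CC(C)(C)[C@@H]4CC[C@@]3(C)O[Si](CC)(CC)CC)C(C)=CC[C@H]2C1=O | intermediate
31 | (4aS,5R,8aR)-4a-(5,7-dihydroxy-4-oxo-4H-chromen-2-yl)-5-(2α,8α-dihydroxydriman-11-yl)-2-methoxy-6-methyl-4a,5,8,8a-tetrahydronaphthalene-1,4-dione (CNP0267683.1) | COC1=CC(=O)[C@@]2(c3cc(=O)c4c(O)cc(O)cc4o3)[C@H](C[C@@H]3[C@@]4(C)C[C@@H](O)CC(C)(C)[C@@H]4CC[C@@]3(C)O)C(C)=CC[C@H]2C1=O | target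

**Count and risks**
Total step count: 21. Longest linear sequence: 15 steps (steps 3–13 and 18–21, from (4R,6R)-actinol).

Steps most likely to fail:

1. Step 20 (annulation). The stabilised anion of 26 may add reversibly to the weak vinylogous acceptor without the ring closing onto the donor-substituted lactone carbonyl. It may also act as a base on the doubly allylic C5′–H and C8′–H2, which would lead to double-bond migration and aromatisation of the cyclohexadiene. The fallback uses known reactions only, sets out from 29 and comes back at 30; it replaces the base-mediated addition by a Lewis-acid-mediated one. Methyl tetronate 24 is converted with i-Pr3SiOTf and Et3N into 4-methoxy-2-(triisopropylsilyloxy)furan F1. Vinylogous Mukaiyama–Michael addition of F1 to 29, activated at the chromone carbonyl by TMSOTf in CH2Cl2 at −78 °C, should give the C8a′-linked butenolide Michael adduct F2 with the new bond anti to the C5′ substituent. LiN(SiMe3)2 then deprotonates C4a′, the position α to the chromone C2, and the carbanion closes onto the lactone carbonyl in a Dieckmann-type acylation, again anti to the C5′ substituent and cis to the C8a′ bond, to give the 1′-hydroxy-2′-methoxy enone F3. Dess–Martin oxidation of the allylic carbinol gives 30.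

2. Step 18 (Diels–Alder reaction). The silyl ether oxygens and the bulk of the decalin may slow the copper catalyst, so that an uncatalysed background reaction erodes the facial selection at C12 and the ortho regiochemistry. The fallback sets out from 18 and comes back at 28; the stereocentre is then accepted as a separable pair. EtAlCl2-promoted Diels–Alder reaction of 18 with methyl propiolate in CH2Cl2 at −78 °C, a standard ortho-selective alkynoate cycloaddition, should give both C6 epimers of the cyclohexadiene ester. After chromatographic separation, methyl (6R)-6-(2α,8α-bis(triethylsilyloxy)driman-11-yl)-5-methylcyclohexa-1,4-diene-1-carboxylate F4 is condensed with the dianion of 23 (LiN(SiMe3)2, THF, −78 °C, Claisen condensation) to give diketone 28, which is cyclised to 29 as in step 19.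

3. Step 8 (key cyclization). Protonation on the wrong face of ring A or at the C8=C9 olefin, proton loss from the C8 cation before the carboxyl closes, and bridging of the benzoate to C10 from the minor ring conformer would all lower the share of the trans-fused 8α-lactone. The fallback sets out from 10 and comes back at 13; it forms the same two bonds with the hydroxyl as terminating group, the best-studied variant of this closure, and restores the lactone oxidation level afterwards. Bu4NF removes the silyl group of 10 to give alcohol 11, now isolated. ClSO3H in 2-nitropropane at −78 °C should close ring B and the tetrahydrofuran to give 2α-benzoyloxy-8α,12-epoxy-13,14,15,16-tetranorlabdane F5. RuCl3 (cat.) with NaIO4 oxidises the ether methylene C12 to the lactone carbonyl and gives 13.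

**Further compounds**
F1 | step 20 | 4-methoxy-2-(triisopropylsilyloxy)furan | COc1cc(O[Si](C(C)C)(C(C)C)C(C)C)oc1
F2 | step 20 | Michael adduct: chromone 29 with H at C4a′ and a 3-methoxy-5-oxo-2,5-dihydrofuran-2-yl group at C8a′, anti to the C5′ substituent (epimers at C4a′ and at the furanone carbon) | COC1=CC(=O)OC1[C@@H]1CC=C(C)[C@@H](C[C@@H]2[C@@]3(C)C[C@@H](O[Si](CC)(CC)CC)CC(C)(C)[C@@H]3CC[C@@]2(C)O[Si](CC)(CC)CC)C1c1cc(=O)c2c(O[Si](C)(C)C(C)(C)C)cc(O[Si](C)(C)C(C)(C)C)cc2o1
F3 | step 20 | (4aS,5R,8aR)-1-hydroxy-2-methoxy enone corresponding to 30, with C1′ as a secondary carbinol (both C1′ epimers) | COC1=CC(=O)[C@@]2(c3cc(=O)c4c(O[Si](C)(C)C(C)(C)C)cc(O[Si](C)(C)C(C)(C)C)cc4o3)[C@H](C[C@@H]3[C@@]4(C)C[C@@H](O[Si](CC)(CC)CC)CC(C)(C)[C@@H]4CC[C@@]3(C)O[Si](CC)(CC)CC)C(C)=CC[C@H]2C1O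
F4 | step 18 | methyl (6R)-6-(2α,8α-bis(triethylsilyloxy)driman-11-yl)-5-methylcyclohexa-1,4-diene-1-carboxylate | COC(=O)C1=CCC=C(C)[C@H]1C[C@@H]1[C@@]2(C)C[C@@H](O[Si](CC)(CC)CC)CC(C)(C)[C@@H]2CC[C@@]1(C)O[Si](CC)(CC)CC
F5 | step 8 | 2α-benzoyloxy-8α,12-epoxy-13,14,15,16-tetranorlabdane | C1C[C@@H]2[C@@]3(C)C[C@@H](OC(=O)c4ccccc4)CC(C)(C)[C@@H]3CC[C@@]2(C)O1
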